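The target is numbered as a tricyclo[5.4.0.0(2,8)]undec-9-en-11-one (C2 quaternary, C6 gem-dimethyl). Everything rests on opening the cyclobutane C1–C2–C8–C7 at C7–C8: C8 is the α-carbon and C2 the β-carbon of a ring A cyclohexenone (carbonyl at C9), and C7 lies 1,3 to C8 across C2. In one operation, methyl cuprate addition to that enone and 4-exo alkylation of the resulting enolate by a side-chain tosylate set the quaternary C2 and close the bicyclo[3.1.1]heptanone. The precursor is a 3,4-disubstituted cyclohex-2-enone; the seven-membered ring is closed later by an aldol reaction across the two one-carbon bridges.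

Key step: step 8

Remark: 1, 5 and 9 are taken as commercial. Tricyclic compounds are numbered as above, bicyclic ones as bicyclo[3.1.1]heptanes, monocyclic ones as cyclohexenones with primed locants for the side chain.

Step 1
Reactants: 1 ethyl 2,2-dimethyl-3-oxobutanoate
Product: 2 ethyl (3R)-3-hydroxy-2,2-dimethylbutanoate
Conditions: H2 (50 atm), RuCl2[(R)-BINAP] (0.5 mol %), EtOH, 50 °C
Reagents that add atoms: none
Why: Noyori asymmetric hydrogenation of a β-keto ester, in which the ester-chelated ketone is reduced from the face selected by the (R)-BINAP ligand to give the (3R)-alcohol; this centre is a temporary control element that is erased in step 13.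

Step 2
Reactants: 2 ethyl (3R)-3-hydroxy-2,2-dimethylbutanoate
Product: 3 ethyl (3R)-3-(methoxymethoxy)-2,2-dimethylbutanoate
Conditions: MOMCl, i-Pr2NEt, CH2Cl2, 0 °C to rt
Reagents that add atoms: chloromethyl methyl ether, COCCl
Why: O-alkylation with an α-chloro ether (MOM protection) gives an ether that survives the organolithium and cuprate steps and can chelate TiCl4 in step 4.

Step 3
Reactants: 3 ethyl (3R)-3-(methoxymethoxy)-2,2-dimethylbutanoate
Product: 4 (3R)-3-(methoxymethoxy)-2,2-dimethylbutanal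
Conditions: i-Bu2AlH, CH2Cl2, −78 °C; aq. potassium sodium tartrate
Reagents that add atoms: none
Why: Partial ester reduction, in which the aluminium hemiacetal is stable at −78 °C and collapses only on work-up; the aldehyde has no α-hydrogen, so it cannot enolise.

Step 4
Reactants: 5 3-ethoxycyclohex-2-en-1-one; 4 (3R)-3-(methoxymethoxy)-2,2-dimethylbutanal
Product: 7 (6R)-3-ethoxy-6-[(1R,3R)-1-hydroxy-3-(methoxymethoxy)-2,2-dimethylbutyl]cyclohex-2-en-1-one, via silyl dienol ether 6 (not isolated)
Conditions: 5, LDA, THF, −78 °C, then Me3SiCl; solvent exchange to CH2Cl2; 4, TiCl4, −78 °C; aq. NaHCO3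
Reagents that add atoms: none
Why: Chelation-controlled Mukaiyama aldol reaction, in which the kinetic C6 enolate (Stork–Danheiser regiochemistry) is trapped as diene 6 and adds through an open transition state to the TiCl4 chelate of the β-alkoxy aldehyde, anti to the methyl group on the chelate ring (1,3-anti) and with 2,3-syn simple selectivity, so that C6 and C1′ should both be set from C3′.

Step 5
Reactants: 7 (6R)-3-ethoxy-6-[(1R,3R)-1-hydroxy-3-(methoxymethoxy)-2,2-dimethylbutyl]cyclohex-2-en-1-one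
Product: 8 (6R)-3-ethoxy-6-[(1R,3R)-3-(methoxymethoxy)-2,2-dimethyl-1-(triethylsilyloxy)butyl]cyclohex-2-en-1-one
Conditions: Et3SiOTf, 2,6-lutidine, CH2Cl2, −78 °C
Reagents that add atoms: triethylsilyl trifluoromethanesulfonate, CC[Si](CC)(CC)OS(=O)(=O)C(F)(F)F
Why: Silylation of the hindered alcohol with a silyl triflate prevents retro-aldol cleavage of an aldolate during the organolithium addition of step 6.

Step 6
Reactants: 8 (6R)-3-ethoxy-6-[(1R,3R)-3-(methoxymethoxy)-2,2-dimethyl-1-(triethylsilyloxy)butyl]cyclohex-2-en-1-one; 9 tributyl[(methoxymethoxy)methyl]stannane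
Product: 12 (4S)-4-[(1R,3R)-1-hydroxy-3-(methoxymethoxy)-2,2-dimethylbutyl]-3-[(methoxymethoxy)methyl]cyclohex-2-en-1-one, via lithiated methoxymethyl ether 10 (not isolated), via tertiary lithium alkoxide 11 (not isolated)
Conditions: 9, n-BuLi, THF, −78 °C; then 8, −78 to −40 °C; then 1 M HCl, THF, 0 °C to rt
Reagents that add atoms: water, O
Why: Stork–Danheiser sequence, in which tin–lithium exchange gives the alkoxymethyllithium, this adds 1,2 to the vinylogous ester carbonyl, and aqueous acid ionises the tertiary allylic alcohol, hydrolyses the enol ether to the transposed enone and cleaves the silyl ether, all without touching the ring stereocentre.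

Step 7
Reactants: 12 (4S)-4-[(1R,3R)-1-hydroxy-3-(methoxymethoxy)-2,2-dimethylbutyl]-3-[(methoxymethoxy)methyl]cyclohex-2-en-1-one
Product: 13 (1R,3R)-3-(methoxymethoxy)-1-{(1S)-2-[(methoxymethoxy)methyl]-4-oxocyclohex-2-en-1-yl}-2,2-dimethylbutyl 4-methylbenzenesulfonate
Conditions: TsCl, Et3N, Me3N·HCl (cat.), CH2Cl2, 0 °C to rt
Reagents that add atoms: 4-methylbenzenesulfonyl chloride, Cc1ccc(cc1)S(Cl)(=O)=O
Why: Sulfonylation at oxygen (retention at carbon) installs the leaving group; a tosylate is chosen over a mesylate because it has no acidic α-hydrogens.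

Step 8
Reactants: 13 (1R,3R)-3-(methoxymethoxy)-1-{(1S)-2-[(methoxymethoxy)methyl]-4-oxocyclohex-2-en-1-yl}-2,2-dimethylbutyl 4-methylbenzenesulfonate
Product: 15 (1S,5R,6S,7R)-6-[(methoxymethoxy)methyl]-7-[(3R)-3-(methoxymethoxy)-2-methylbutan-2-yl]-6-methylbicyclo[3.1.1]heptan-2-one, via lithium enolate 14 (not isolated)
Conditions: Me2CuLi (from CuI and MeLi), Et2O, −40 to 0 °C; then HMPA, THF, 0 to 40 °C
Reagents that add atoms: lithium dimethylcuprate, [Li+].C[Cu-]C
Why: The cuprate adds methyl to the β-carbon of the enone (C3 of 13, the future C2 of the target) through a copper π-complex and reductive elimination, anti to the pseudoaxial side chain at C4, which should give the quaternary centre and a regiodefined lithium enolate at C2 of 13 (future C8) that deprotonation could not provide. On warming with HMPA the enolate carbon displaces the side-chain tosylate in a 4-exo-tet SN2 reaction with inversion at the carbinol carbon (future C7), which closes the cyclobutane and with it the bicyclo[3.1.1]heptan-2-one. The closest known reactions are conjugate addition–cycloalkylation sequences of sulfonyloxy enones and the keto tosylate cyclisations that give pinane-type bicyclo[3.1.1]heptanones. The configuration at the quaternary carbon is controlled by the C4 stereocentre of 13 (trans addition), that at the enolate carbon by the geometric need for a 1,3-diaxial bridge, and that at the former carbinol carbon by the tosylate configuration, whose inversion places the bulky chain exo on the side of the alkoxymethyl group. The step needs C- over O-alkylation and substitution over elimination: O-alkylation would give a bridgehead enol ether and is excluded by Bredt's rule, and the tosylate carbon has a single β-hydrogen and faces a weakly basic enolate.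

Step 9
Reactants: 15 (1S,5R,6S,7R)-6-[(methoxymethoxy)methyl]-7-[(3R)-3-(methoxymethoxy)-2-methylbutan-2-yl]-6-methylbicyclo[3.1.1]heptan-2-one
Product: 16 (1S,5R,6S,7R)-6-[(methoxymethoxy)methyl]-7-[(3R)-3-(methoxymethoxy)-2-methylbutan-2-yl]-6-methylbicyclo[3.1.1]hept-3-en-2-one
Conditions: IBX, DMSO, 70 °C
Reagents that add atoms: none
Why: IBX-mediated α,β-dehydrogenation of the ketone, which can only go towards C3–C4 because C1 is a bridgehead, so a single enone should form.

Step 10
Reactants: 16 (1S,5R,6S,7R)-6-[(methoxymethoxy)methyl]-7-[(3R)-3-(methoxymethoxy)-2-methylbutan-2-yl]-6-methylbicyclo[3.1.1]hept-3-en-2-one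
Product: 17 (1S,2S,5R,6S,7R)-6-[(methoxymethoxy)methyl]-7-[(3R)-3-(methoxymethoxy)-2-methylbutan-2-yl]-2,6-dimethylbicyclo[3.1.1]hept-3-en-2-ol
Conditions: MeLi, THF, −78 °C; aq. NH4Cl
Reagents that add atoms: methyllithium, [Li]C
Why: 1,2-Addition of the hard organolithium to the enone carbonyl, expected from the face anti to the C6 methyl group that projects over the carbonyl bridge; the new carbinol centre is lost in step 11.

Step 11
Reactants: 17 (1S,2S,5R,6S,7R)-6-[(methoxymethoxy)methyl]-7-[(3R)-3-(methoxymethoxy)-2-methylbutan-2-yl]-2,6-dimethylbicyclo[3.1.1]hept-3-en-2-ol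
Product: 18 (1R,5R,6R,7S)-6-[(methoxymethoxy)methyl]-7-[(3R)-3-(methoxymethoxy)-2-methylbutan-2-yl]-4,6-dimethylbicyclo[3.1.1]hept-3-en-2-one
Conditions: pyridinium chlorochromate (C5H5NH[CrO3Cl]), 4 Å molecular sieves, CH2Cl2, rt
Reagents that add atoms: pyridinium chlorochromate, [O-][Cr](=O)(=O)Cl.c1cc[nH+]cc1
Why: Babler–Dauben oxidative transposition, in which the chromate ester of the tertiary allylic alcohol undergoes a [3,3]-shift and is oxidised at the other allylic terminus, placing the carbonyl next to the other bridgehead and the methyl group on the alkene, as in ring A of the target.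

Step 12
Reactants: 18 (1R,5R,6R,7S)-6-[(methoxymethoxy)methyl]-7-[(3R)-3-(methoxymethoxy)-2-methylbutan-2-yl]-4,6-dimethylbicyclo[3.1.1]hept-3-en-2-one
Product: 19 (1R,5R,6R,7S)-7-[(3R)-3-hydroxy-2-methylbutan-2-yl]-6-(hydroxymethyl)-4,6-dimethylbicyclo[3.1.1]hept-3-en-2-one
Conditions: HCl (cat.), MeOH, 40 °C
Reagents that add atoms: none
Why: Acid-catalysed acetal exchange with methanol removes both MOM groups; the cross-ring enone and the cyclobutane should tolerate dilute methanolic acid.

Step 13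
Reactants: 19 (1R,5R,6R,7S)-7-[(3R)-3-hydroxy-2-methylbutan-2-yl]-6-(hydroxymethyl)-4,6-dimethylbicyclo[3.1.1]hept-3-en-2-one
Product: 20 (1R,5R,6R,7S)-4,6-dimethyl-7-(2-methyl-3-oxobutan-2-yl)-2-oxobicyclo[3.1.1]hept-3-ene-6-carbaldehyde
Conditions: Dess–Martin periodinane, NaHCO3, CH2Cl2, rt
Reagents that add atoms: none
Why: Dess–Martin oxidation converts the neopentyl primary alcohol into a non-enolisable aldehyde and the secondary alcohol into a methyl ketone under buffered conditions, removing the temporary carbinol centre.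

Step 14
Reactants: 20 (1R,5R,6R,7S)-4,6-dimethyl-7-(2-methyl-3-oxobutan-2-yl)-2-oxobicyclo[3.1.1]hept-3-ene-6-carbaldehyde
Product: 21 (1R,2R,3R,7S,8R)-3-hydroxy-2,6,6,9-tetramethyltricyclo[5.4.0.0(2,8)]undec-9-ene-5,11-dione
Conditions: proline (30 mol %, whichever enantiomer leads to the 3R alcohol), DMSO, rt
Reagents that add atoms: none
Why: Proline-catalysed intramolecular aldol reaction, in which the enamine of the methyl ketone attacks the aldehyde on the neighbouring one-carbon bridge and closes the seven-membered ring through the C3–C4 bond; the two aldehyde faces differ only through remote groups, so the catalyst (enamine and carboxylic acid transition state) is expected to set C3 as R.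

Step 15
Reactants: 21 (1R,2R,3R,7S,8R)-3-hydroxy-2,6,6,9-tetramethyltricyclo[5.4.0.0(2,8)]undec-9-ene-5,11-dione
Product: 22 (1R,2R,3R,5R,7S,8R)-5-hydroxy-2,6,6,9-tetramethyl-11-oxotricyclo[5.4.0.0(2,8)]undec-9-en-3-yl 3-methylbut-2-enoate
Conditions: 3-methylbut-2-enal (6 equiv), SmI2 (30 mol %), THF, −10 °C
Reagents that add atoms: 3-methylbut-2-enal, CC(C)=CC=O
Why: Evans–Tishchenko reduction, in which the samarium-bound hemiacetal formed from the C3 hydroxyl and the enal delivers hydride intramolecularly to the C5 ketone through a six-membered transition state, giving the 1,3-anti (5R) alcohol and leaving the 3-methylbut-2-enoate on O3 in the same operation.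

Step 16
Reactants: 22 (1R,2R,3R,5R,7S,8R)-5-hydroxy-2,6,6,9-tetramethyl-11-oxotricyclo[5.4.0.0(2,8)]undec-9-en-3-yl 3-methylbut-2-enoate
Product: 23 (1R,2R,3R,5R,7S,8R)-2,6,6,9-tetramethyl-5-(3-methylbutanoyloxy)-11-oxotricyclo[5.4.0.0(2,8)]undec-9-en-3-yl 3-methylbut-2-enoate
Conditions: 3-methylbutanoyl chloride, pyridine, DMAP (cat.), CH2Cl2, 0 °C
Reagents that add atoms: 3-methylbutanoyl chloride, CC(C)CC(Cl)=O
Why: Acylation of the remaining hindered secondary alcohol under nucleophilic catalysis at low temperature, which limits 1,3-acyl migration, completes the mixed diester.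

Compound list
1 | ethyl 2,2-dimethyl-3-oxobutanoate | CCOC(=O)C(C)(C)C(C)=O | starting material
2 | ethyl (3R)-3-hydroxy-2,2-dimethylbutanoate | CCOC(=O)C(C)(C)[C@@H](C)O | intermediate
3 | ethyl (3R)-3-(methoxymethoxy)-2,2-dimethylbutanoate | CCOC(=O)C(C)(C)[C@@H](C)OCOC | intermediate
4 | (3R)-3-(methoxymethoxy)-2,2-dimethylbutanal | O=CC(C)(C)[C@@H](C)OCOC | intermediate
5 | 3-ethoxycyclohex-2-en-1-one | CCOC1=CC(=O)CCC1 | starting material
6 | 1-ethoxy-3-(trimethylsilyloxy)cyclohexa-1,3-diene (not isolated) | CCOC1=CC(O[Si](C)(C)C)=CCC1 | intermediate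
7 | (6R)-3-ethoxy-6-[(1R,3R)-1-hydroxy-3-(methoxymethoxy)-2,2-dimethylbutyl]cyclohex-2-en-1-one | CCOC1=CC(=O)[C@H](CC1)[C@@H](O)C(C)(C)[C@@H](C)OCOC | intermediate
8 | (6R)-3-ethoxy-6-[(1R,3R)-3-(methoxymethoxy)-2,2-dimethyl-1-(triethylsilyloxy)butyl]cyclohex-2-en-1-one | CCOC1=CC(=O)[C@H](CC1)[C@@H](O[Si](CC)(CC)CC)C(C)(C)[C@@H](C)OCOC | intermediate
9 | tributyl[(methoxymethoxy)methyl]stannane | CCCC[Sn](CCCC)(CCCC)COCOC | starting material
10 | (methoxymethoxy)methyllithium (not isolated) | [Li]COCOC | intermediate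
11 | lithium (6R)-3-ethoxy-1-[(methoxymethoxy)methyl]-6-[(1R,3R)-3-(methoxymethoxy)-2,2-dimethyl-1-(triethylsilyloxy)butyl]cyclohex-2-en-1-olate, both C1 epimers (not isolated) | [Li+].CCOC1=CC([O-])(COCOC)[C@H](CC1)[C@@H](O[Si](CC)(CC)CC)C(C)(C)[C@@H](C)OCOC | intermediate
12 | (4S)-4-[(1R,3R)-1-hydroxy-3-(methoxymethoxy)-2,2-dimethylbutyl]-3-[(methoxymethoxy)methyl]cyclohex-2-en-1-one | O=C1C=C(COCOC)[C@H](CC1)[C@@H](O)C(C)(C)[C@@H](C)OCOC | intermediate
13 | (1R,3R)-3-(methoxymethoxy)-1-{(1S)-2-[(methoxymethoxy)methyl]-4-oxocyclohex-2-en-1-yl}-2,2-dimethylbutyl 4-methylbenzenesulfonate | O=C1C=C(COCOC)[C@H](CC1)[C@@H](OS(=O)(=O)c1ccc(C)cc1)C(C)(C)[C@@H](C)OCOC | intermediate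
14 | lithium (3S,4S)-3-[(methoxymethoxy)methyl]-3-methyl-4-[(1R,3R)-3-(methoxymethoxy)-2,2-dimethyl-1-(4-methylbenzenesulfonyloxy)butyl]cyclohex-1-en-1-olate (not isolated) | [Li+].[O-]C1=C[C@@](C)(COCOC)[C@H](CC1)[C@@H](OS(=O)(=O)c1ccc(C)cc1)C(C)(C)[C@@H](C)OCOC | intermediate
15 | (1S,5R,6S,7R)-6-[(methoxymethoxy)methyl]-7-[(3R)-3-(methoxymethoxy)-2-methylbutan-2-yl]-6-methylbicyclo[3.1.1]heptan-2-one | C[C@@H](OCOC)C(C)(C)[C@@H]1[C@H]2CCC(=O)[C@@H]1[C@]2(COCOC)C | intermediate
16 | (1S,5R,6S,7R)-6-[(methoxymethoxy)methyl]-7-[(3R)-3-(methoxymethoxy)-2-methylbutan-2-yl]-6-methylbicyclo[3.1.1]hept-3-en-2-one | C[C@@H](OCOC)C(C)(C)[C@@H]1[C@H]2C=CC(=O)[C@@H]1[C@]2(COCOC)C | intermediate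
17 | (1S,2S,5R,6S,7R)-6-[(methoxymethoxy)methyl]-7-[(3R)-3-(methoxymethoxy)-2-methylbutan-2-yl]-2,6-dimethylbicyclo[3.1.1]hept-3-en-2-ol | C[C@@H](OCOC)C(C)(C)[C@@H]1[C@H]2C=C[C@](C)(O)[C@@H]1[C@]2(COCOC)C | intermediate
18 | (1R,5R,6R,7S)-6-[(methoxymethoxy)methyl]-7-[(3R)-3-(methoxymethoxy)-2-methylbutan-2-yl]-4,6-dimethylbicyclo[3.1.1]hept-3-en-2-one | C[C@@H](OCOC)C(C)(C)[C@@H]1[C@H]2C(=O)C=C(C)[C@@H]1[C@]2(COCOC)C | intermediate
19 | (1R,5R,6R,7S)-7-[(3R)-3-hydroxy-2-methylbutan-2-yl]-6-(hydroxymethyl)-4,6-dimethylbicyclo[3.1.1]hept-3-en-2-one | C[C@@H](O)C(C)(C)[C@@H]1[C@H]2C(=O)C=C(C)[C@@H]1[C@]2(CO)C | intermediate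
20 | (1R,5R,6R,7S)-4,6-dimethyl-7-(2-methyl-3-oxobutan-2-yl)-2-oxobicyclo[3.1.1]hept-3-ene-6-carbaldehyde | CC(=O)C(C)(C)[C@@H]1[C@H]2C(=O)C=C(C)[C@@H]1[C@]2(C=O)C | intermediate
21 | (1R,2R,3R,7S,8R)-3-hydroxy-2,6,6,9-tetramethyltricyclo[5.4.0.0(2,8)]undec-9-ene-5,11-dione | O[C@@H]1CC(=O)C(C)(C)[C@@H]2[C@H]3C(=O)C=C(C)[C@@H]2[C@]31C | intermediate
22 | (1R,2R,3R,5R,7S,8R)-5-hydroxy-2,6,6,9-tetramethyl-11-oxotricyclo[5.4.0.0(2,8)]undec-9-en-3-yl 3-methylbut-2-enoate | CC(C)=CC(=O)O[C@@H]1C[C@@H](O)C(C)(C)[C@@H]2[C@H]3C(=O)C=C(C)[C@@H]2[C@]31C | intermediate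
23 | (1R,2R,3R,5R,7S,8R)-2,6,6,9-tetramethyl-5-(3-methylbutanoyloxy)-11-oxotricyclo[5.4.0.0(2,8)]undec-9-en-3-yl 3-methylbut-2-enoate | CC(C)=CC(=O)O[C@@H]1C[C@@H](OC(=O)CC(C)C)C(C)(C)[C@@H]2[C@H]3C(=O)C=C(C)[C@@H]2[C@]31C | target

Total step count: 16. Longest linear sequence: 16 steps (1 to 23; 5 and 9 enter as commercial materials).

Steps most likely to fail

Step 8. The enolate may fail to displace the tosylate, because substitution at a carbon flanked by a quaternary centre is slow and elimination or proton transfer can win under the forcing conditions. The fallback separates the two events and sets out from 13. The cuprate adduct is quenched cold (Me2CuLi, Et2O, −40 °C; aq. NH4Cl) to give (1R,3R)-3-(methoxymethoxy)-1-{(1S,2R)-2-[(methoxymethoxy)methyl]-2-methyl-4-oxocyclohexyl}-2,2-dimethylbutyl 4-methylbenzenesulfonate F1. IBX (DMSO, 70 °C), which can only dehydrogenate away from the quaternary carbon, gives (1R,3R)-3-(methoxymethoxy)-1-{(1S,6R)-6-[(methoxymethoxy)methyl]-6-methyl-4-oxocyclohex-2-en-1-yl}-2,2-dimethylbutyl 4-methylbenzenesulfonate F2. LDA (THF/HMPA, −78 °C to rt) then forms the only available α′-enolate of this enone, and its 4-exo alkylation gives 16 directly, where the route is rejoined (step 9 is then not needed).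

Step 4. Facial selectivity at the aldehyde or syn simple selectivity may be poor if chelated and open pathways compete, and this would erode both relative and absolute control.

Step 14. Enamine formation at the hindered methyl ketone may be too slow, or catalyst control over the aldehyde face may be incomplete. The fallback closes the ring without facial control and sets out from 20. LiN(SiMe3)2 (THF, −78 °C) forms the methyl ketone enolate, which adds to the aldehyde to give 21 together with (1R,2R,3S,7S,8R)-3-hydroxy-2,6,6,9-tetramethyltricyclo[5.4.0.0(2,8)]undec-9-ene-5,11-dione F3. The epimers are separated, F3 is returned to 20 by retro-aldol cleavage (DBU, toluene, rt) and resubmitted, and the route is rejoined at 21.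

Further compounds
F1 | step 8 | (1R,3R)-3-(methoxymethoxy)-1-{(1S,2R)-2-[(methoxymethoxy)methyl]-2-methyl-4-oxocyclohexyl}-2,2-dimethylbutyl 4-methylbenzenesulfonate | O=C1C[C@@](C)(COCOC)[C@H](CC1)[C@@H](OS(=O)(=O)c1ccc(C)cc1)C(C)(C)[C@@H](C)OCOC
F2 | step 8 | (1R,3R)-3-(methoxymethoxy)-1-{(1S,6R)-6-[(methoxymethoxy)methyl]-6-methyl-4-oxocyclohex-2-en-1-yl}-2,2-dimethylbutyl 4-methylbenzenesulfonate | O=C1C[C@@](C)(COCOC)[C@H](C=C1)[C@@H](OS(=O)(=O)c1ccc(C)cc1)C(C)(C)[C@@H](C)OCOC
F3 | step 14 | (1R,2R,3S,7S,8R)-3-hydroxy-2,6,6,9-tetramethyltricyclo[5.4.0.0(2,8)]undec-9-ene-5,11-dione | O[C@H]1CC(=O)C(C)(C)[C@@H]2[C@H]3C(=O)C=C(C)[C@@H]2[C@]31C
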